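The cyclopentane (ring A) bears the lactone oxygen on C1, a carbon flanked by the CH2 group C2 and by C5, and is fused to the cyclohexane (ring B) through the quaternary CH2OAc carbon C3 and the methine C4: the retron of a cyclopent-2-enone made from CO (C1), a 1,1-disubstituted alkene (C2=C3) and an alkyne (C4≡C5). A cobalt-catalysed intramolecular Pauson–Khand reaction of a 1,7-enyne, whose two arms sit trans on the preformed cycloheptene (ring C), forms C3–C4 and C5–C1 (and C1–C2) in one operation, closes rings A and B and sets the quaternary centre; the angular group then directs the hydrogens at C4, C5 and C1 to the opposite face.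

Key step: step 13

Atom labels (target): ring A = C1 (CH–O), C2 (CH2), C3 (quaternary, carries C18H2OAc), C4 (CH), C5 (CH); ring B = C3, C6, C7, C8 (quaternary, carries methyl C19), C9, C4; ring C = C8, C10, C11, C12 (carries methyl C20), C13, C14, C9; lactone = C1–O–C16(=O)–C15(=C17H2)–C5. β is the face of C18, α the opposite face.
Assumption: 1, 2, 13 and (2-bromoethoxy)(tert-butyl)dimethylsilane are purchased; the enantiomer of p-tol-BINAP in step 2 is the one that gives the 4S lactone 5 (written as R).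

Step 1
Reactants: 1 4-bromo-2-methylbut-1-ene; 2 4-bromofuran-2(5H)-one
Product: 4 4-(3-methylbut-3-en-1-yl)furan-2(5H)-one, via alkylzinc bromide 3 (not isolated)
Conditions: 1, Zn dust, LiCl, THF, 40 °C; then 2, PdCl2(dppf) (3 mol%), THF, rt
Reagents that add atoms: none
Why: Zinc insertion into the primary bromide and Negishi cross-coupling with the vinylogous acyl bromide join the future C9 to its C14–C13–C12 chain; no stereocentre is formed.

Step 2
Reactants: 4 4-(3-methylbut-3-en-1-yl)furan-2(5H)-one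
Product: 5 (4S)-4-(3-methylbut-3-en-1-yl)dihydrofuran-2(3H)-one
Conditions: CuCl (5 mol%), NaOt-Bu (5 mol%), (R)-p-tol-BINAP (5 mol%), (MeO)2MeSiH, t-BuOH, toluene, 0 °C
Reagents that add atoms: none
Why: Copper hydride-catalysed asymmetric conjugate reduction of a β-substituted butenolide, in which the chiral bisphosphine–CuH delivers hydride to one enantioface of the β-carbon and so sets C9, while the isolated 1,1-disubstituted alkene is left alone.

Step 3
Reactants: 5 (4S)-4-(3-methylbut-3-en-1-yl)dihydrofuran-2(3H)-one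
Product: 7 (3S,4S)-3-methyl-4-(3-methylbut-3-en-1-yl)dihydrofuran-2(3H)-one, via lithium enolate 6 (not isolated)
Conditions: LiN(i-Pr)2 (LDA), THF, −78 °C; MeI, −78 to −40 °C
Reagents that add atoms: iodomethane, CI
Why: Lactone enolate alkylation in which methyl enters anti to the C9 side chain (3,4-trans); this carbon is made planar again in step 4.

Step 4
Reactants: 7 (3S,4S)-3-methyl-4-(3-methylbut-3-en-1-yl)dihydrofuran-2(3H)-one
Product: 9 (3S,4S)-3-methyl-4-(3-methylbut-3-en-1-yl)-3-(prop-2-en-1-yl)dihydrofuran-2(3H)-one, via lithium enolate 8 (not isolated)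
Conditions: LDA, THF, −78 °C; allyl bromide, DMPU, −78 to −20 °C
Reagents that add atoms: allyl bromide, C=CCBr
Why: A second enolate alkylation builds the quaternary C8: the electrophile again approaches anti to the adjacent C9 chain, so allyl (C10, C11) ends trans and methyl C19 cis to that chain.

Step 5
Reactants: 9 (3S,4S)-3-methyl-4-(3-methylbut-3-en-1-yl)-3-(prop-2-en-1-yl)dihydrofuran-2(3H)-one
Product: 10 (3aS,8aS)-6,8a-dimethyl-3,3a,4,5,8,8a-hexahydro-1H-cyclohepta[c]furan-1-one
Conditions: second-generation Grubbs catalyst (5 mol%), CH2Cl2 (5 mM), 40 °C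
Reagents that add atoms: none
Why: Ring-closing metathesis of the allyl group with the 1,1-disubstituted alkene should give the trisubstituted cycloheptene (ring C, C11=C12) trans-fused to the lactone; no stereocentre changes.

Step 6
Reactants: 10 (3aS,8aS)-6,8a-dimethyl-3,3a,4,5,8,8a-hexahydro-1H-cyclohepta[c]furan-1-one
Product: 11 (3aS,8aS)-6,8a-dimethyl-3,3a,4,5,8,8a-hexahydro-1H-cyclohepta[c]furan-1-ol (lactol, anomer mixture)
Conditions: i-Bu2AlH (1.1 equiv), CH2Cl2, −78 °C; Rochelle salt work-up
Reagents that add atoms: none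
Why: Half-reduction of the α-quaternary γ-lactone stops at the lactol because the tetrahedral aluminate is stable at −78 °C.

Step 7
Reactants: 11 lactol
Product: 12 [(1S,2R)-2-ethenyl-2,5-dimethylcyclohept-4-en-1-yl]methanol (ethenyl trans to CH2OH)
Conditions: Ph3PCH3Br, KOt-Bu (3 equiv each), THF, 0 to 50 °C
Reagents that add atoms: methyltriphenylphosphonium bromide, C[P+](c1ccccc1)(c1ccccc1)c1ccccc1.[Br-]
Why: Wittig methylenation of the open hydroxy-aldehyde form of the lactol turns the former lactone carbon into the vinyl group C7=C6 and frees the primary alcohol on the future C4.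

Step 8
Reactants: 13 2-bromoprop-2-en-1-ol
Product: 14 [(2-bromoprop-2-en-1-yl)oxy]tri(propan-2-yl)silane
Conditions: i-Pr3SiCl, imidazole, DMF, rt
Reagents that add atoms: chlorotri(propan-2-yl)silane, CC(C)[Si](Cl)(C(C)C)C(C)C
Why: Standard silylation of a primary alcohol, which protects the future C18 oxygen through all later steps.

Step 9
Reactants: 12 [(1S,2R)-2-ethenyl-2,5-dimethylcyclohept-4-en-1-yl]methanol; 14 [(2-bromoprop-2-en-1-yl)oxy]tri(propan-2-yl)silane
Product: 16 ring C alcohol with the C7–C6–C3(=C2H2)–C18H2OTIPS chain on C8 and CH2OH on C9 (chains trans), via alkylborane 15 (not isolated)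
Conditions: 9-BBN-H dimer (2.4 equiv B–H), THF, rt; then 14, PdCl2(dppf) (5 mol%), AsPh3, K3PO4 (3 M aq.), DMF, rt
Reagents that add atoms: none
Why: Anti-Markovnikov hydroboration of the monosubstituted vinyl group (the trisubstituted ring alkene is far slower, the alcohol is held as its borinate) and B-alkyl Suzuki–Miyaura coupling with the vinyl bromide form the C6–C3 bond.

Step 10
Reactants: 16 ring C alcohol
Product: 17 the corresponding C4 aldehyde
Conditions: Dess–Martin periodinane, NaHCO3, CH2Cl2, 0 °C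
Reagents that add atoms: none
Why: Dess–Martin oxidation of the primary alcohol under buffered conditions, which should avoid epimerisation at C9.

Step 11
Reactants: 17 C4 aldehyde
Product: 18 the 1,1-dibromoalkene (C4H=C5Br2)
Conditions: CBr4, PPh3, Zn dust, CH2Cl2, rt (ylide preformed); then 17, 0 °C to rt
Reagents that add atoms: carbon tetrabromide, BrC(Br)(Br)Br
Why: First stage of the Corey–Fuchs homologation (Wittig-type dibromo-olefination), which adds C5.

Step 12
Reactants: 18 1,1-dibromoalkene
Product: 20 enyne: ring C with the C2=C3 exocyclic alkene chain on C8 and C4≡C5–C15H2–C16H2OTBS on C9, via lithium acetylide 19 (not isolated)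
Conditions: n-BuLi (2.2 equiv), THF, −78 to 0 °C; then HMPA, BrCH2CH2OSiMe2t-Bu, −78 °C to rt
Reagents that add atoms: (2-bromoethoxy)(tert-butyl)dimethylsilane, BrCCO[Si](C)(C)C(C)(C)C
Why: Second Corey–Fuchs stage (lithium–bromine exchange, Fritsch–Buttenberg–Wiechell rearrangement, deprotonation) gives the lithium acetylide, which is alkylated by the primary bromide.

Step 13
Reactants: 20 enyne
Product: 21 tricyclic enone: C1 ketone, C4=C5 alkene, C3 quaternary with β-CH2OTIPS, C5 carrying CH2CH2OTBS
Conditions: Co2(CO)8 (20 mol%), tetramethylthiourea (1.2 equiv), CO (1 atm), toluene, 70 °C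
Reagents that add atoms: carbon monoxide, [C-]#[O+]
Why: Intramolecular Pauson–Khand [2+2+1] cycloaddition: the alkyne binds the dicobalt carbonyl, the pendant 1,1-disubstituted alkene inserts into the Co–C4 bond (C3–C4 formed), CO inserts and reductive elimination forms C5–C1 and C1–C2. The closest known reaction type is the thiourea-promoted, cobalt-catalysed Pauson–Khand cyclization of 1,7-enynes that build angular quaternary centres. Ring B closes by 6-exo insertion of the alkene across the four-atom tether C6–C7–C8–C9, and ring A closes as the carbonylative five-membered ring of the [2+2+1] process. C3 is the only new stereocentre: the trans-fused cycloheptene locks the forming cyclohexane in the chair with methyl C19 axial, and the flat cyclopentenone (C4 is sp2) can leave C3 only through an equatorial C3–C2 bond, so CH2OTIPS ends axial and anti to C19. The step needs chemoselectivity for the exocyclic alkene over the ring C alkene, which is trisubstituted and could only give a strained bridged adduct, and regioselectivity, which the tether fixes (C5 next to the carbonyl).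

Step 14
Reactants: 21 tricyclic enone
Product: 23 trans-fused ketone (H-4 α, H-5 α, side chain on C5 β), via lithium enolate 22 (not isolated)
Conditions: Li (5 equiv), NH3 (l)/THF, t-BuOH (1.0 equiv), −78 °C; isoprene; then solid NH4Cl, −78 °C; cold neutral work-up
Reagents that add atoms: none
Why: Birch-type conjugate reduction in which the β-carbanion at C4 is protonated axially, anti to the vicinal axial C3–C18 bond (trans A/B fusion), and the C5=C1 enolate is then protonated kinetically at C5 from the α face, away from C9 and C18, which places the side chain β.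

Step 15
Reactants: 23 trans-fused ketone
Product: 24 1β-alcohol
Conditions: LiBH(s-Bu)3 (L-Selectride), THF, −78 °C
Reagents that add atoms: none
Why: The bulky hydride attacks the ketone from the α face, opposite the angular CH2OTIPS and the C5 side chain, so the C1 hydroxyl ends β and cis to that chain.

Step 16
Reactants: 24 1β-alcohol
Product: 25 diol (C1–OH, C16–OH)
Conditions: PPTS, MeOH, rt
Reagents that add atoms: none
Why: Acid-catalysed methanolysis removes the unhindered primary TBS ether while the neopentyl TIPS ether on C18 stays.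

Step 17
Reactants: 25 diol
Product: 28 cis-fused γ-lactone, via hydroxy aldehyde 26 (not isolated), via lactol 27 (not isolated)
Conditions: TEMPO (20 mol%), PhI(OAc)2 (2.5 equiv), CH2Cl2, rt
Reagents that add atoms: none
Why: Oxoammonium (TEMPO) oxidation of the primary alcohol gives the aldehyde, which closes onto the cis C1 hydroxyl and is oxidised on to the lactone (oxidative lactonisation of a 1,4-diol).

Step 18
Reactants: 28 cis-fused γ-lactone
Product: 32 α-methylene lactone (C18 silyl ether), via lithium enolate 29 (not isolated), via Mannich base 30 (not isolated), via ammonium iodide 31 (not isolated)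
Conditions: LDA, THF, −78 °C; CH2=NMe2+ I−, −78 °C to rt; then MeI, MeOH, rt; then NaHCO3 (aq.), CH2Cl2
Reagents that add atoms: Eschenmoser's salt (N,N-dimethylmethyleneiminium iodide), C=[N+](C)C.[I-]
Why: Mannich reaction of the lactone enolate at C15, N-methylation and Hofmann-type elimination install the C15=C17 methylene; the transient C15 stereocentre is destroyed.

Step 19
Reactants: 32 α-methylene lactone (C18 silyl ether)
Product: 33 C18 primary alcohol
Conditions: HF·pyridine, pyridine, THF, 0 °C to rt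
Reagents that add atoms: none
Why: Fluoride-mediated desilylation under buffered acidic conditions, which spares the Michael-acceptor lactone.

Step 20
Reactants: 33 C18 primary alcohol
Product: 34 C18 acetate (11,12-alkene)
Conditions: Ac2O, pyridine, DMAP (cat.), CH2Cl2, rt
Reagents that add atoms: acetic anhydride, CC(=O)OC(C)=O
Why: DMAP-catalysed acetylation of the neopentyl primary alcohol.

Step 21
Reactants: 34 C18 acetate (11,12-alkene)
Product: 35 target, CNP0149939.1 (11β,12β-epoxide)
Conditions: m-CPBA, NaHCO3, CH2Cl2, 0 °C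
Reagents that add atoms: 3-chloroperoxybenzoic acid, OOC(=O)c1cccc(Cl)c1
Why: Prilezhaev epoxidation picks the electron-rich trisubstituted ring C alkene over the electron-poor methylene lactone, and the peracid adds to the convex β face of the locked cycloheptene chair, anti to axial methyl C19 and syn to H-9, setting C11 and C12.

Compound list
1 | 4-bromo-2-methylbut-1-ene | C=C(C)CCBr | starting material
2 | 4-bromofuran-2(5H)-one | O=C1C=C(Br)CO1 | starting material
3 | (3-methylbut-3-en-1-yl)zinc bromide | C=C(C)CC[Zn]Br | intermediate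
4 | 4-(3-methylbut-3-en-1-yl)furan-2(5H)-one | O=C1C=C(CCC(C)=C)CO1 | intermediate
5 | (4S)-4-(3-methylbut-3-en-1-yl)dihydrofuran-2(3H)-one | O=C1C[C@H](CCC(C)=C)CO1 | intermediate
6 | lithium enolate of 5 | [Li]OC1=C[C@H](CCC(C)=C)CO1 | intermediate
7 | (3S,4S)-3-methyl-4-(3-methylbut-3-en-1-yl)dihydrofuran-2(3H)-one (3,4-trans) | O=C1[C@@H](C)[C@H](CCC(C)=C)CO1 | intermediate
8 | lithium enolate of 7 | [Li]OC1=C(C)[C@H](CCC(C)=C)CO1 | intermediate
9 | (3S,4S)-3-methyl-4-(3-methylbut-3-en-1-yl)-3-(prop-2-en-1-yl)dihydrofuran-2(3H)-one (allyl trans to the C4 chain) | O=C1[C@@](C)(CC=C)[C@H](CCC(C)=C)CO1 | intermediate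
10 | (3aS,8aS)-6,8a-dimethyl-3,3a,4,5,8,8a-hexahydro-1H-cyclohepta[c]furan-1-one (trans-fused) | O=C1[C@@]2(C)CC=C(C)CC[C@@H]2CO1 | intermediate
11 | (3aS,8aS)-6,8a-dimethyl-3,3a,4,5,8,8a-hexahydro-1H-cyclohepta[c]furan-1-ol (anomer mixture) | OC1[C@@]2(C)CC=C(C)CC[C@@H]2CO1 | intermediate
12 | [(1S,2R)-2-ethenyl-2,5-dimethylcyclohept-4-en-1-yl]methanol | C=C[C@@]1(C)CC=C(C)CC[C@@H]1CO | intermediate
13 | 2-bromoprop-2-en-1-ol | OCC(Br)=C | starting material
14 | [(2-bromoprop-2-en-1-yl)oxy]tri(propan-2-yl)silane | C=C(Br)CO[Si](C(C)C)(C(C)C)C(C)C | intermediate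
15 | C6-(9-BBN) alkylborane of 12, alcohol as 9-BBN borinate | C1CC2CCCC(C1)B2CC[C@@]3(C)CC=C(C)CC[C@@H]3COB4C5CCCC4CCC5 | intermediate
16 | (2,5-dimethyl-2-{3-[(triisopropylsilyloxy)methyl]but-3-en-1-yl}cyclohept-4-en-1-yl)methanol, C8 chain trans to CH2OH, C19 cis to CH2OH | C=C(CO[Si](C(C)C)(C(C)C)C(C)C)CC[C@@]1(C)CC=C(C)CC[C@@H]1CO | intermediate
17 | corresponding cycloheptenecarbaldehyde (C4 aldehyde) | C=C(CO[Si](C(C)C)(C(C)C)C(C)C)CC[C@@]1(C)CC=C(C)CC[C@@H]1C=O | intermediate
18 | corresponding 2,2-dibromoethenyl compound | C=C(CO[Si](C(C)C)(C(C)C)C(C)C)CC[C@@]1(C)CC=C(C)CC[C@@H]1C=C(Br)Br | intermediate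
19 | corresponding lithium acetylide | C=C(CO[Si](C(C)C)(C(C)C)C(C)C)CC[C@@]1(C)CC=C(C)CC[C@@H]1C#C[Li] | intermediate
20 | 1,7-enyne: C9 carries C≡C–CH2CH2OTBS, C8 carries methyl and CH2CH2C(=CH2)CH2OTIPS, arms trans | C=C(CO[Si](C(C)C)(C(C)C)C(C)C)CC[C@@]1(C)CC=C(C)CC[C@@H]1C#CCCO[Si](C)(C)C(C)(C)C | intermediate
21 | tricyclic cyclopentenone: C1=O, C4=C5, C3 with β-CH2OTIPS, C5 with CH2CH2OTBS, C19 α, H-9 β | O=C1C[C@]2(CO[Si](C(C)C)(C(C)C)C(C)C)CC[C@@]3(C)CC=C(C)CC[C@@H]3C2=C1CCO[Si](C)(C)C(C)(C)C | intermediate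
22 | lithium C1(O)=C5 enolate, H-4 α | [Li]OC1C[C@]2(CO[Si](C(C)C)(C(C)C)C(C)C)CC[C@@]3(C)CC=C(C)CC[C@@H]3[C@H]2C=1CCO[Si](C)(C)C(C)(C)C | intermediate
23 | trans-fused C1 ketone, H-4 α, H-5 α, C5 side chain β | O=C1C[C@]2(CO[Si](C(C)C)(C(C)C)C(C)C)CC[C@@]3(C)CC=C(C)CC[C@@H]3[C@H]2[C@H]1CCO[Si](C)(C)C(C)(C)C | intermediate
24 | 1β-alcohol of 23 | O[C@H]1C[C@]2(CO[Si](C(C)C)(C(C)C)C(C)C)CC[C@@]3(C)CC=C(C)CC[C@@H]3[C@H]2[C@H]1CCO[Si](C)(C)C(C)(C)C | intermediate
25 | diol (C1β–OH, C16–OH), C18–OTIPS | O[C@H]1C[C@]2(CO[Si](C(C)C)(C(C)C)C(C)C)CC[C@@]3(C)CC=C(C)CC[C@@H]3[C@H]2[C@H]1CCO | intermediate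
26 | hydroxy aldehyde (C16 aldehyde) | O[C@H]1C[C@]2(CO[Si](C(C)C)(C(C)C)C(C)C)CC[C@@]3(C)CC=C(C)CC[C@@H]3[C@H]2[C@H]1CC=O | intermediate
27 | lactol (C16 hemiacetal, anomer mixture) | C1C(O)O[C@H]2C[C@]3(CO[Si](C(C)C)(C(C)C)C(C)C)CC[C@@]4(C)CC=C(C)CC[C@@H]4[C@H]3[C@@H]12 | intermediate
28 | cis-fused γ-lactone on the β face, C15 as CH2, C18–OTIPS | C1C(=O)O[C@H]2C[C@]3(CO[Si](C(C)C)(C(C)C)C(C)C)CC[C@@]4(C)CC=C(C)CC[C@@H]4[C@H]3[C@@H]12 | intermediate
29 | lithium enolate of 28 | C1=C(O[Li])O[C@H]2C[C@]3(CO[Si](C(C)C)(C(C)C)C(C)C)CC[C@@]4(C)CC=C(C)CC[C@@H]4[C@H]3[C@@H]12 | intermediate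
30 | C15 dimethylaminomethyl lactone (Mannich base, C15 epimers) | CN(C)CC1C(=O)O[C@H]2C[C@]3(CO[Si](C(C)C)(C(C)C)C(C)C)CC[C@@]4(C)CC=C(C)CC[C@@H]4[C@H]3[C@@H]12 | intermediate
31 | C15 trimethylammoniomethyl lactone iodide | C[N+](C)(C)CC1C(=O)O[C@H]2C[C@]3(CO[Si](C(C)C)(C(C)C)C(C)C)CC[C@@]4(C)CC=C(C)CC[C@@H]4[C@H]3[C@@H]12.[I-] | intermediate
32 | α-methylene lactone, C18–OTIPS, 11,12-alkene | C=C1C(=O)O[C@H]2C[C@]3(CO[Si](C(C)C)(C(C)C)C(C)C)CC[C@@]4(C)CC=C(C)CC[C@@H]4[C@H]3[C@@H]12 | intermediate
33 | α-methylene lactone, C18–OH, 11,12-alkene | C=C1C(=O)O[C@H]2C[C@]3(CO)CC[C@@]4(C)CC=C(C)CC[C@@H]4[C@H]3[C@@H]12 | intermediate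
34 | α-methylene lactone, C18–OAc, 11,12-alkene | C=C1C(=O)O[C@H]2C[C@]3(COC(C)=O)CC[C@@]4(C)CC=C(C)CC[C@@H]4[C@H]3[C@@H]12 | intermediate
35 | CNP0149939.1 (11β,12β-epoxide of 34) | C=C1C(=O)O[C@H]2C[C@]3(COC(C)=O)CC[C@@]4(C)C[C@H]5O[C@@]5(C)CC[C@@H]4[C@H]3[C@@H]12 | target

Total step count: 21. Longest linear sequence: 20 steps (steps 1–7 and 9–21; step 8 makes the coupling partner 14).

Steps most likely to fail

Step 13. The hindered 1,1-disubstituted alkene may fail to insert, so that the reaction stalls at the alkyne–cobalt stage or the alkyne oligomerises. Fallback: from 20, a nickel-mediated enyne–isocyanide [2+2+1] cyclization (Ni(cod)2, PBu3, 2,6-dimethylphenyl isocyanide, THF, rt to 50 °C) should give the N-(2,6-dimethylphenyl)imine of the enone F1, in which the isocyanide carbon takes the place of CO and the same two ring bonds are formed. Hydrolysis (oxalic acid, THF/H2O) returns to 21.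

Step 14. Protonation at C4 may occur from the β face (cis ring fusion), or the kinetically set C5 centre may epimerise during work-up. Fallback: from 21, Luche reduction (NaBH4, CeCl3·7H2O, MeOH, −78 °C, hydride from the α face) should give the 1β-allylic alcohol F2. Redox isomerisation with [Ir(cod)(PCy3)(py)]PF6 (activated with H2, then degassed, THF, rt) then moves H-1 suprafacially over the α face to C4. The enol tautomerises under neutral conditions, with protonation of C5 from the α face, and the route is rejoined at 23.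

Step 21. The peracid may attack the α face of the cycloheptene, so that facial selectivity is poor. Fallback: from 34, N-bromosuccinimide in THF/H2O (0 °C) should give the bromohydrin F3 (11α-bromo, 12β-hydroxy) by anti opening of the α-bromonium ion at the tertiary carbon. K2CO3 in acetone then closes the β-epoxide with inversion at C11, arriving at 35.

Further compounds
F1 | step 13 | N-(2,6-dimethylphenyl)imine of enone 21 | Cc1cccc(C)c1N=C1C[C@]2(CO[Si](C(C)C)(C(C)C)C(C)C)CC[C@@]3(C)CC=C(C)CC[C@@H]3C2=C1CCO[Si](C)(C)C(C)(C)C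
F2 | step 14 | 1β-allylic alcohol of enone 21 (C4=C5 retained) | O[C@H]1C[C@]2(CO[Si](C(C)C)(C(C)C)C(C)C)CC[C@@]3(C)CC=C(C)CC[C@@H]3C2=C1CCO[Si](C)(C)C(C)(C)C
F3 | step 21 | 11α-bromo-12β-hydroxy bromohydrin of 34 | C=C1C(=O)O[C@H]2C[C@]3(COC(C)=O)CC[C@@]4(C)C[C@H](Br)[C@@](C)(O)CC[C@@H]4[C@H]3[C@@H]12
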